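## Retrosynthetic overview

1. The target is a 2-butanoyl-4,4-dimethylcyclohexane-1,3,5-trione ring (enol form) joined through a CH2 group to a 3-butanoyl-4,6-dihydroxy-2,5-dimethylphenyl ring. Trione ring numbering used below: C1 = ring C=O between the two substituted carbons, C2 = butanoyl-bearing carbon, C3, C4 = CMe2, C5, C6 = CH2-bearing carbon.
2. Enabling feature: the phenolic oxygen on the aromatic carbon ortho to the bridge, the two aromatic carbons, the bridge CH2, C6 and the carbonyl carbon C1 are the six atoms of a latent aryl lactone ring (3,4-dihydrocoumarin). C5, C4, C3, C2 and the butanoyl C=O are a latent 3,3-dimethylpyran-2,4-dione, and the quaternary C4 forbids any aromatising side path.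
3. Key disconnection: bonds C5–C6 and C1–C2, leading back to a 6-butanoyl-7-hydroxy-dihydrocoumarin and 3,3-dimethyl-6-propylpyran-2,4-dione. The lactone enolate opens the pyrandione, and the 1,3-diketonate so released closes C2 onto C1 and expels the phenoxide.
4. The dihydrocoumarin comes from 2,5-dimethylresorcinol and acrylic acid, then Fries butanoylation. The pyrandione comes from tert-butyl acetoacetate by gem-dimethylation, Claisen acylation with butanoyl chloride and cyclodehydration.
5. Ring order: aryl lactone ring (step 1), enol lactone ring (step 5), carbocyclic trione ring last (step 6), in which both temporary lactone rings are opened; the aromatic ring is bought.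

Key step: step 6

Remark on the chemistry: the target is an achiral, tautomerisable β-triketone. The drawn dienol tautomer is assumed to be the form obtained after acidic work-up, so no stereocentre and no tautomer control has to be planned.

## Route

Step 1
Reactants: 1 2,5-dimethylbenzene-1,3-diol; 2 prop-2-enoic acid (acrylic acid)
Product: 4 7-hydroxy-5,8-dimethyl-3,4-dihydro-2H-chromen-2-one, via hydroxy acid 3 (not isolated)
Conditions: acrylic acid (1.0 equiv), Amberlyst-15, PhMe, reflux, Dean–Stark
Reagents that add atoms: none
Why: Acid-catalysed Friedel–Crafts conjugate addition of the resorcinol carbon C4 (ortho and para to the two hydroxyls; C4 and C6 are equivalent by symmetry) to acrylic acid, then lactonisation onto the adjacent hydroxyl, is the standard hydroarylation route to 3,4-dihydrocoumarins, and one equivalent of the acid limits a second annulation.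

Step 2
Reactants: 4 7-hydroxy-5,8-dimethyl-3,4-dihydro-2H-chromen-2-one; 5 butanoyl chloride
Product: 7 6-butanoyl-7-hydroxy-5,8-dimethyl-3,4-dihydro-2H-chromen-2-one, via aryl butanoate 6 (not isolated)
Conditions: PrCOCl (1.1 equiv), AlCl3 (3 equiv), ClCH2CH2Cl, 0 to 80 °C; cold 1 M HCl
Reagents that add atoms: none
Why: O-acylation followed by AlCl3-promoted Fries rearrangement places the butanoyl group on C6, the only unsubstituted ring carbon and ortho to the phenol, while the lactone has no free ortho position for a Fries shift of its own.

Step 3
Reactants: 8 tert-butyl 3-oxobutanoate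
Product: 9 tert-butyl 2,2-dimethyl-3-oxobutanoate
Conditions: MeI (2.5 equiv), K2CO3 (3 equiv), DMF, 23 to 40 °C
Reagents that add atoms: iodomethane, CI
Why: Exhaustive C-methylation of the β-keto ester enolate (acetoacetic ester alkylation) creates the quaternary carbon that becomes C4 of the trione ring and removes every acidic hydrogen between the two carbonyls.

Step 4
Reactants: 9 tert-butyl 2,2-dimethyl-3-oxobutanoate; 5 butanoyl chloride
Product: 10 tert-butyl 2,2-dimethyl-3,5-dioxooctanoate
Conditions: LiN(SiMe3)2 (1.05 equiv), PhMe–THF, 0 °C; PrCOCl (0.5 equiv); 1 M HCl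
Reagents that add atoms: none
Why: Crossed Claisen C-acylation of the only possible ketone enolate of 9 by the acid chloride, with the second enolate equivalent taking up the acidic proton of the new 1,3-diketone, should give 10 without over-acylation; unreacted 9 should be recoverable.

Step 5
Reactants: 10 tert-butyl 2,2-dimethyl-3,5-dioxooctanoate
Product: 12 3,3-dimethyl-6-propyl-2H-pyran-2,4(3H)-dione, via keto acid 11 (not isolated)
Conditions: CF3CO2H–CH2Cl2 (1:2), 0 °C; then (CF3CO)2O (1.5 equiv), 0 to 23 °C; evaporation, short-path distillation
Reagents that add atoms: none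
Why: Acidolysis of the tert-butyl ester and cyclodehydration of the 3,5-dioxo acid through its mixed trifluoroacetic anhydride, with the enol oxygen of the C5 ketone closing the six-membered enol lactone, follows the established conversion of β,δ-diketo acids into pyran-2,4-diones and avoids aqueous handling of the activated lactone.

Step 6
Reactants: 7 6-butanoyl-7-hydroxy-5,8-dimethyl-3,4-dihydro-2H-chromen-2-one; 12 3,3-dimethyl-6-propyl-2H-pyran-2,4(3H)-dione
Product: 14 2-butanoyl-6-[(3-butanoyl-4,6-dihydroxy-2,5-dimethylphenyl)methyl]-3,5-dihydroxy-4,4-dimethylcyclohexa-2,5-dien-1-one, via Claisen adduct 13 (not isolated)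
Conditions: LiN(SiMe3)2 (2.1 equiv), THF, −78 °C; 12 (1.2 equiv), −78 °C; LiN(SiMe3)2 (1.0 equiv), −78 °C; MgBr2·OEt2 (2.5 equiv), −78 to 23 °C; 1 M HCl
Reagents that add atoms: none
Why: Proposed new method: the dilithium phenoxide–lactone enolate of 7 attacks the enol-lactone carbonyl of 12 (bond C5–C6 of the trione ring) and the tetrahedral intermediate opens to adduct 13, releasing a 1,3-diketonate whose central carbon (C2) then attacks the aryl-lactone carbonyl C1 and expels the aryloxide (directly, or after E1cB loss of the same aryloxide from the C6 enolate to an acylketene), so that two C–C bonds form, both temporary lactone rings open and the acylfilicinic ring closes in one flask. The closest known reaction types are the crossed Claisen acylation of lactone enolates by enol esters, the Baker–Venkataraman O-to-C acyl transfer of aryl esters and the Claisen-mode cyclisation of 3,5,7-triketo esters to acylphloroglucinols; their combination as a lactone-plus-lactone [4+2] annulation is the new element. The carbocycle closes in a 6-exo Dieckmann mode (trig on the lactone carbonyl, dig on the ketene), made irreversible by formation of the strongly acidic β-triketone enolate. No stereocentre is set, because C6 of 13 is epimerisable and ends as an enol carbon of the achiral product. The step needs enolisation of the lactone α-CH2 rather than the butanoyl α-CH2, attack at the lactone carbonyl of 12, and Claisen rather than aldol or O-acyl closure: the free 7-OH, deprotonated first, makes the neighbouring aryl ketone a vinylogous carboxylate whose α-hydrogens should be much less acidic than those of the E-configured aryl lactone, the enol-ester carbonyl is the most electrophilic site of 12 (its ketone is a vinylogous ester), the quaternary C4 rules out aromatising aldol paths, and any O-acylated enol lactone remains an activated ester that can reopen until the C-acylated sink is reached. The second charge of base is held back until 12 is present because each adduct carries a new acidic C–H that would otherwise quench a second lactone enolate, and MgBr2·OEt2 is added before warming because magnesium chelation of the diketonate oxygens leaves C2 as its nucleophilic site.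

## Compound list

1 | 2,5-dimethylbenzene-1,3-diol (2,5-dimethylresorcinol) | Cc1cc(O)c(C)c(O)c1 | starting material
2 | prop-2-enoic acid (acrylic acid) | C=CC(=O)O | starting material
3 | 3-(2,4-dihydroxy-3,6-dimethylphenyl)propanoic acid (formed in the flask, not isolated) | OC(=O)CCc1c(C)cc(O)c(C)c1O | intermediate
4 | 7-hydroxy-5,8-dimethyl-3,4-dihydro-2H-chromen-2-one | O=C1CCc2c(C)cc(O)c(C)c2O1 | intermediate
5 | butanoyl chloride | CCCC(=O)Cl | starting material
6 | 5,8-dimethyl-2-oxo-3,4-dihydro-2H-chromen-7-yl butanoate (formed in the flask, not isolated) | CCCC(=O)Oc1cc(C)c2CCC(=O)Oc2c1C | intermediate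
7 | 6-butanoyl-7-hydroxy-5,8-dimethyl-3,4-dihydro-2H-chromen-2-one | CCCC(=O)c1c(O)c(C)c2OC(=O)CCc2c1C | intermediate
8 | tert-butyl 3-oxobutanoate (tert-butyl acetoacetate) | CC(=O)CC(=O)OC(C)(C)C | starting material
9 | tert-butyl 2,2-dimethyl-3-oxobutanoate | CC(=O)C(C)(C)C(=O)OC(C)(C)C | intermediate
10 | tert-butyl 2,2-dimethyl-3,5-dioxooctanoate | CCCC(=O)CC(=O)C(C)(C)C(=O)OC(C)(C)C | intermediate
11 | 2,2-dimethyl-3,5-dioxooctanoic acid (formed in the flask, not isolated) | CCCC(=O)CC(=O)C(C)(C)C(=O)O | intermediate
12 | 3,3-dimethyl-6-propyl-2H-pyran-2,4(3H)-dione | CCCC1=CC(=O)C(C)(C)C(=O)O1 | intermediate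
13 | 6-butanoyl-3-(2,2-dimethyl-3,5-dioxooctanoyl)-7-hydroxy-5,8-dimethyl-3,4-dihydro-2H-chromen-2-one (racemic and configurationally labile at C3; formed in the flask, not isolated) | CCCC(=O)CC(=O)C(C)(C)C(=O)C1Cc2c(C)c(C(=O)CCC)c(O)c(C)c2OC1=O | intermediate
14 | 2-butanoyl-6-[(3-butanoyl-4,6-dihydroxy-2,5-dimethylphenyl)methyl]-3,5-dihydroxy-4,4-dimethylcyclohexa-2,5-dien-1-one | CCCC(=O)C1=C(O)C(C)(C)C(O)=C(Cc2c(C)c(C(=O)CCC)c(O)c(C)c2O)C1=O | target

## Step count and risks

Total step count: 6. Longest linear sequence: 4 steps (8 to 9 to 10 to 12 to 14).

Steps most likely to fail: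

Step 6 (proposed new method). What may go wrong: enolisation at the butanoyl side chain instead of the lactone, conjugate attack of the enolate on the pyrandione, or ring closure through a diketonate oxygen or by aldol addition instead of C-acylation at C2. The fallback uses the classical methylene-bridge assembly, sets out from 1 and 5 and comes back at 14. Friedel–Crafts acylation of 1 with 5 (AlCl3, PhNO2, 23 °C) should give 1-(2,4-dihydroxy-3,6-dimethylphenyl)butan-1-one F1. A Mannich reaction at its single free ring position (aqueous CH2O, Me2NH, EtOH, 23 °C) should give 1-{5-[(dimethylamino)methyl]-2,4-dihydroxy-3,6-dimethylphenyl}butan-1-one F2. Separately, C,C-dimethylation of commercial 1-(2,4,6-trihydroxyphenyl)butan-1-one (MeI, NaOMe, MeOH) should give 2-butanoyl-3,5-dihydroxy-4,4-dimethylcyclohexa-2,5-dien-1-one F3. Heating F2 with F3 (dioxane, 100 °C) should expel dimethylamine, and the o-quinone methide so formed should be captured by C6 of F3 in a Michael addition to give 14.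

Step 2. What may go wrong: intermolecular acyl transfer from the aryl lactone under AlCl3 (Fries-type oligomerisation), or incomplete migration of the butanoyl group into the hindered position between hydroxyl and methyl. The fallback reverses the order of ketone and lactone installation, sets out from 1 and 5 and comes back at 7. Friedel–Crafts acylation of the free resorcinol 1 with 5 (AlCl3, PhNO2, 23 °C) should give 1-(2,4-dihydroxy-3,6-dimethylphenyl)butan-1-one F4 (the same ketone as F1). Hydroarylation of 2 by the single free ring carbon of F4 with lactonisation onto the only adjacent hydroxyl (MeSO3H, 70 °C) should then give 7, so that no Fries step is run on a lactone.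

Step 5. What may go wrong: decarboxylation of the β-keto acid during ester cleavage, or hydrolytic ring opening of the enol lactone during isolation. The fallback builds the ring from a malonyl dichloride and a regiodefined silyl enol ether, sets out from 5 and comes back at 12. Acylation of Me3SiCH2MgCl with 5 (CuI cat., THF, −30 °C) should give 1-(trimethylsilyl)pentan-2-one F5. A thermal Brook-type 1,3-shift of silicon from carbon to oxygen (neat, 150 °C) should give trimethyl(pent-1-en-2-yloxy)silane F6 with the double bond fixed at the terminal carbon. C-acylation of F6 by dimethylpropanedioyl dichloride (Et2O, −20 to 23 °C) should give 2,2-dimethyl-3,5-dioxooctanoyl chloride F7, which should close to 12 by enol O-acylation without any free acid or water being involved.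

Further compounds
F1 | step 6 | 1-(2,4-dihydroxy-3,6-dimethylphenyl)butan-1-one | CCCC(=O)c1c(C)cc(O)c(C)c1O
F2 | step 6 | 1-{5-[(dimethylamino)methyl]-2,4-dihydroxy-3,6-dimethylphenyl}butan-1-one | CCCC(=O)c1c(C)c(CN(C)C)c(O)c(C)c1O
F3 | step 6 | 2-butanoyl-3,5-dihydroxy-4,4-dimethylcyclohexa-2,5-dien-1-one | CCCC(=O)C1=C(O)C(C)(C)C(O)=CC1=O
F4 | step 2 | 1-(2,4-dihydroxy-3,6-dimethylphenyl)butan-1-one | CCCC(=O)c1c(C)cc(O)c(C)c1O
F5 | step 5 | 1-(trimethylsilyl)pentan-2-one | CCCC(=O)C[Si](C)(C)C
F6 | step 5 | trimethyl(pent-1-en-2-yloxy)silane | CCCC(=C)O[Si](C)(C)C
F7 | step 5 | 2,2-dimethyl-3,5-dioxooctanoyl chloride | CCCC(=O)CC(=O)C(C)(C)C(Cl)=O
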